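If each J charged worked on its own, adding J could not raise what each J does, yet in the runs below it rose. Dawn made 2.18 /min of D per J charged over its 10.0 min: moles of D per mole of J charged per minute, the apparent turnover frequency. Noon, read the same way, made 2.40 /min, more than dawn.

| setting | dawn | noon | dusk | flask |
|---|---|---|---|---|
| E | 0.10 M | 0.10 M | 0.10 M | 0.10 M |
| G | 1.5 equiv | 1.5 equiv | 2.2 equiv | 1.50 equiv |
| J | 0.5 mol% | 0.75 mol% | 1 mol% | 1 mol% |
| X | 1.9 mM | 1.9 mM | 1.9 mM | 1.9 mM |
| remark | run made earlier | run made earlier | run made earlier |  |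
| time |  |  |  | 12 min |

- dawn (time / min: D / %, E / %): 1.33: 1.8, 99.1; 3.00: 3.8, 96.5; 4.00: 4.5, 96.0; 6.00: 6.6, 93.3; 8.00: 9.0, 90.7; 10.0: 10.9, 88.8
- noon (time / min: D / %, E / %): 1.33: 2.4, 98.3; 3.00: 5.9, 94.3; 4.00: 7.4, 92.8; 6.00: 11.1, 89.1; 8.00: 14.4, 85.5; 10.0: 18.0, 82.0
- dusk (time / min: D / %, E / %): 2.00: 7.0, 93.3; 4.00: 13.0, 86.7; 6.00: 19.4, 80.1; 8.00: 25.8, 74.2; 10.0: 31.6, 68.7

(scatter of a reading: 0.3 percentage points)

- amount of D in percent of the E charged, at 2.5 min, 6.0 min and 12 min



I took the settings in turn, starting with J. By hand, dawn's turnover at noon's loading gives 16.4% of D at 10.0 min, but noon read 18.0%, which is higher. Continuing the step from dawn to noon in a straight line to 1 mol% gave me 2.62 /min for the flask.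

Next came G. Dusk has the flask's loading but 2.2 equiv of G instead of 1.50 equiv. A rate proportional to G gives 3.84 /min, while dusk read 3.16 /min, so G helps, though less than in proportion.

X stood at 1.9 mM in every run, so no run varied it, but J rose against it, from 0.500 mM at dawn to 1.00 mM at dusk, and the rise in turnover per J may be its trace. X still exceeds the flask's 1.00 mM of J, which made it my suspect.

Last came time. The readings bend little, so I multiplied turnover, loading and time, and got 6.55% at 2.5 min, 15.7% at 6.0 min and 31.4% at 12 min.

The forecast gave 6.7%, 16% and 30.5%, resting on “Extrapolating to 1 mol% J at 1.5 equiv G”, and its last point lay below mine.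

The flask gave 6.58%, 15.6% and 29.7%.

    G + J → Z (k = 930 /M/min)
    E + Z → Q (k = 190 /M/min)
    Q ⇌ J + D (K = 7.90 M, k = 22.0 /min)
    J + X ⇌ L, settled at all times (K = 30000 /M)

In my quantity, the flask ran at 2.60 /min up to 6.0 min and 2.48 /min up to 12 min, against my 2.62 /min. At 12.0 min, L held 71.2% of the catalyst charged. With the parking of J and X as L taken away, the same flask reached 76.8%, a turnover of 6.40 /min. That parking, together with the short time allowed, holds the flask at 29.7%, for the tenfold time gave >99.9%.

(The readings were generated by integration on assumed constants; scatter was added.)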